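The readings are calculated for an exercise; scatter was added.

If the south-west flask had stopped, the next step was a new charge and not a remedy. That was the decision I had to make.

| flask | starting material | partner | temperature | remark | time |
|---|---|---|---|---|---|
| south-west | 0.052 M | 0.078 M | 0 °C | the very flask that is asked about, followed so far |  |
| south | 0.10 M | 0.078 M | −5 °C | run made earlier |  |
| flask | 0.052 M | 0.0780 M | 0 °C |  | 4.0 d |

| run | time / h | target / % |
|---|---|---|
| south-west | 5.00 | 37.0 |
| south-west | 10.0 | 36.5 |
| south-west | 25.0 | 36.4 |
| south-west | 60.0 | 36.1 |
| south | 0.833 | 14.2 |
| south | 2.00 | 28.4 |
| south | 2.50 | 32.4 |
| south | 4.00 | 35.8 |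

(standard deviation of a reading: 0.5 percentage points)

- ash: at 4.0 d take out 90 % of the target then present, then wait 4.0 d
- alder: change nothing and wait 4.0 d more
- larch: at 4.0 d raise the temperature by 25 K, then wait 4.0 d
- elm: at 4.0 d add partner, 100 % of the amount charged, then wait 4.0 d

- removed target is counted in
- additions bring no volume worth counting

- target, in percent of the starting material first charged, at 4.0 d
- the remedy with the largest gain of target, or "none" below 2 percentage points (ash / alder / larch / elm / none)
- target present, with what was taken out counted in, in percent of the starting material first charged, after alder
- target present, with what was taken out counted in, in percent of the starting material first charged, after elm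

The south-west readings fell by 0.9 percentage points from first to last, against a scatter of 0.5 points. So I took them as one plateau. My own reading was a fork: each part of the starting material became target or was lost. I used the even fork, with odds of 1, as the zero of the scale.

y = mean south-west reading = 36.5 %

o = y/(1 − y) = 0.575

I called o the fork odds: target per part of the charge that did not become target. The south-west flask lay below even. The last reading of the south run gave 0.558, with about twice the starting material, the same partner and −5 °C. So I let the odds follow the partner charge in proportion:

r = partner charged, as a fraction of the south-west charge

o′ = r·o, and y′ = o′/(1 + o′)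

The plateau had stood since 5.00 h, so I expected no late remedy to reach it. I put the flask at 36.5 % for all three amounts, chose none, and planned to raise the partner at the start of the next run.

The forecast gave 36 % (35.2 % to 36.8 %), 35.7 %, 35.8 % and none. Its ground differed from mine: “something is used up in proportion to the charge”.

    intermediate → side product (k = 0.970 /h, Ea = 77.0 kJ/mol)
    partner → decomposed reagent (k = 0.280 /h, Ea = 80.0 kJ/mol)
    partner + intermediate → target (k = 11.0 /M/h, Ea = 46.0 kJ/mol)
    starting material → intermediate (k = 3.20 /h, Ea = 83.0 kJ/mol)
    (constants at 0 °C)

The flask gave 36.5 %, then 36.5 % after alder and 36.5 % after elm. The four remedies gained 0 points each, so the answer was none. At 96.0 h it held 36.5 % target against 63.5 % side product, which is odds of 0.575. The neighbour flask was charged with 0.31 M of partner, all else held, so r = 3.97, o′ = 2.28 and y′ = 69.6 %. It gave 73.4 % target, 3.8 points above that reckoning, and 26.6 % side product.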